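Unit 1 is the flavanone whose ring B bears the ether oxygen, unit 2 the one substituted at C6. Ring C of unit 1 (O1, C2, C3, C4, C4a, C8a) contains the O1–C2–C3–C4 chain of a 4-aryl-β-lactone, closed by two adjacent carbons of ring A. The route rests on inserting 3,5-bis(benzyloxy)benzyne into the acyl–oxygen bond (C4–O1) of an (S)-β-lactone. One operation forms C8a–O1 and C4a–C4, expands the ring from four to six atoms, installs ring A and leaves C2 untouched. The C5 oxygen beside C4a steers the aryne. The lactone is grown on an aldehyde carrying unit 2 as an achiral chromone, arylated enantioselectively afterwards.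

Key step: step 8

Remark: the four starting materials are taken as catalogue chemicals, and atom numbers follow flavanone nomenclature (O1, C2, C3, C4, C4a, C5 to C8, C8a).

Step 1
Reactants: 1 3,5-bis(benzyloxy)phenol
Product: 2 3,5-bis(benzyloxy)phenyl N-isopropylcarbamate
Conditions: i-PrNCO, Et3N (cat.), CH2Cl2, 23 °C
Reagents that add atoms: isopropyl isocyanate, CC(C)N=C=O
Why: Base-catalysed addition of the phenol to the isocyanate (carbamoylation) installs a directing group for ortho-metalation that can later be removed under mild, non-hydrolytic conditions.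

Step 2
Reactants: 2 3,5-bis(benzyloxy)phenyl N-isopropylcarbamate
Product: 6 3,5-bis(benzyloxy)-2-(trimethylsilyl)phenyl N-isopropylcarbamate, via N-silyl carbamate 3 (not isolated), via aryllithium 4 (not isolated), via bis-silyl carbamate 5 (not isolated)
Conditions: TBSOTf, TMEDA, Et2O, 0 to 23 °C; n-BuLi, TMEDA, −78 °C; TMSCl, −78 to 23 °C; aq. NaHSO4
Reagents that add atoms: chlorotrimethylsilane, C[Si](C)(C)Cl
Why: Directed ortho-metalation: transient N-silylation masks the N–H, the carbamate and the flanking benzyloxy group then direct lithiation cooperatively to C2 (C2 and C6 are equivalent), chlorotrimethylsilane traps the aryllithium, and the acidic work-up removes only the N-silyl group.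

Step 3
Reactants: 6 3,5-bis(benzyloxy)-2-(trimethylsilyl)phenyl N-isopropylcarbamate
Product: 8 3,5-bis(benzyloxy)-2-(trimethylsilyl)phenyl trifluoromethanesulfonate, via silylphenol 7 (not isolated)
Conditions: DBU, Et2NH, MeCN, 40 °C; then PhNTf2, 23 °C
Reagents that add atoms: N-phenylbis(trifluoromethanesulfonimide), O=S(=O)(N(c1ccccc1)S(=O)(=O)C(F)(F)F)C(F)(F)F
Why: E1cB cleavage of the N–H carbamate by DBU releases the phenoxide (diethylamine scavenges the isocyanate), which is sulfonylated in the same flask by PhNTf2, the standard end of a 2-(trimethylsilyl)aryl triflate synthesis.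

Step 4
Reactants: 9 1-[2,4-bis(benzyloxy)-6-hydroxyphenyl]ethan-1-one
Product: 11 1-[2,4-bis(benzyloxy)-3,6-dihydroxyphenyl]ethan-1-one, via aryl sulfate 10 (not isolated)
Conditions: K2S2O8, KOH, H2O–pyridine, 0 to 23 °C; then aq. HCl, 70 °C
Reagents that add atoms: potassium persulfate, [K+].[K+].[O-]S(=O)(=O)OOS(=O)(=O)[O-]
Why: Elbs persulfate oxidation: the phenolate attacks the peroxide oxygen through the carbon para to the free hydroxyl (C3, the only para site), and acid hydrolysis of the aryl sulfate frees the new phenol while the benzyl ethers stay.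

Step 5
Reactants: 11 1-[2,4-bis(benzyloxy)-3,6-dihydroxyphenyl]ethan-1-one; 12 4-fluorobenzaldehyde
Product: 13 4-[3-acetyl-2,6-bis(benzyloxy)-4-hydroxyphenoxy]benzaldehyde
Conditions: K2CO3, DMF (degassed, Ar), 90 °C
Reagents that add atoms: none
Why: Nucleophilic aromatic substitution (addition–elimination) on the formyl-activated fluoride; the C6 hydroxyl is tied up in a hydrogen bond with the acetyl group and its phenoxide is delocalised into it, so the C3 phenoxide reacts, and exclusion of air protects the hydroquinone.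

Step 6
Reactants: 13 4-[3-acetyl-2,6-bis(benzyloxy)-4-hydroxyphenoxy]benzaldehyde
Product: 15 4-{[5,7-bis(benzyloxy)-4-oxo-4H-chromen-6-yl]oxy}benzaldehyde, via enaminone 14 (not isolated)
Conditions: Me2NCH(OMe)2, toluene, 90 °C; then conc. HCl, CH2Cl2, 40 °C
Reagents that add atoms: N,N-dimethylformamide dimethyl acetal, COC(OC)N(C)C
Why: Enaminone route to chromones: the methyl ketone condenses with the amide acetal, and acid then triggers addition of the ortho-hydroxyl to the enaminone carbon and loss of dimethylamine, which supplies C2 of the chromone and leaves the non-enolisable aldehyde untouched.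

Step 7
Reactants: 15 4-{[5,7-bis(benzyloxy)-4-oxo-4H-chromen-6-yl]oxy}benzaldehyde
Product: 16 (4S)-4-(4-{[5,7-bis(benzyloxy)-4-oxo-4H-chromen-6-yl]oxy}phenyl)oxetan-2-one
Conditions: AcCl (slow addition), i-Pr2NEt, O-trimethylsilylquinidine (15 mol%), LiClO4, CH2Cl2–Et2O, −78 °C
Reagents that add atoms: acetyl chloride, CC(=O)Cl
Why: Alkaloid-catalysed ketene–aldehyde [2+2] cycloaddition (acyl halide–aldehyde cyclocondensation): ketene made in situ gives a chiral ammonium enolate that adds to the LiClO4-activated aldehyde through a closed transition state and lactonises, the quinidine-derived catalyst fixing the new C4 stereocentre as S (its pseudoenantiomer gives R), while the chromone carbonyl, a vinylogous ester, does not compete.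

Step 8
Reactants: 16 (4S)-4-(4-{[5,7-bis(benzyloxy)-4-oxo-4H-chromen-6-yl]oxy}phenyl)oxetan-2-one; 8 3,5-bis(benzyloxy)-2-(trimethylsilyl)phenyl trifluoromethanesulfonate
Product: 19 (2S)-5,7-bis(benzyloxy)-2-(4-{[5,7-bis(benzyloxy)-4-oxo-4H-chromen-6-yl]oxy}phenyl)-2,3-dihydro-4H-chromen-4-one, via aryne 17 (not isolated), via acyl fluoride alkoxide 18 (not isolated)
Conditions: CsF, 18-crown-6, THF, 0 to 23 °C, slow addition of 8 (2 equiv)
Reagents that add atoms: none
Why: Proposed new method: fluoride releases the aryne 17 from 8 and, as a hard nucleophile, opens the strained acyl–oxygen bond of 16 reversibly to the alkoxide 18, whose oxygen adds to the aryne; the aryl anion so formed attacks the acyl fluoride and gives fluoride back, so that two arene carbons are inserted into the C4–O1 bond and the four-membered ring becomes the six-membered ring C. The closest known reaction types are the aryne insertion into the N–C(O) bond of N–H β-lactams (ring expansion to 2,3-dihydroquinolin-4-ones), the aryne C–O insertion of carboxylic acids to o-hydroxyaryl ketones, the aryne annulation of salicylates to xanthones and the ring-expanding acyl-alkylation of cyclic β-keto esters with this very aryne, but the acyl–oxygen bond of a lactone has not been used in this way. The only ring closed is ring C, by a 6-exo-trig acyl substitution of the C4a anion at C4 after intermolecular C8a–O1 bond formation. No stereocentre is created: the C2–O1, C2–C3 and C2–aryl bonds are never broken, so the S configuration of 16 is carried into 19 with retention. The regioselectivity needed (oxygen at C8a, acyl at C4a beside the C5 oxygen) is secured by the inductive distortion of a 3-alkoxyaryne, which sends nucleophiles to the remote aryne carbon, and the reverse order of events (fluoride to that carbon, aryl anion to the lactone carbonyl, displacement of the ortho-fluoride by the freed alkoxide) ends in the same constitution. The chemoselectivity needed is acyl–oxygen cleavage rather than attack at the benzylic C2 or deprotonation at C3, which ring strain, the hard nucleophile, the aprotic medium and the low temperature should favour, while the chromone and the benzyl ethers offer no acidic hydrogen.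

Step 9
Reactants: 19 (2S)-5,7-bis(benzyloxy)-2-(4-{[5,7-bis(benzyloxy)-4-oxo-4H-chromen-6-yl]oxy}phenyl)-2,3-dihydro-4H-chromen-4-one; 20 [4-(benzyloxy)phenyl]boronic acid
Product: 21 (2S)-5,7-bis(benzyloxy)-2-[4-({(2S)-5,7-bis(benzyloxy)-2-[4-(benzyloxy)phenyl]-4-oxo-3,4-dihydro-2H-chromen-6-yl}oxy)phenyl]-2,3-dihydro-4H-chromen-4-one
Conditions: [Rh(OH)(cod)]2 (3 mol%), (S)-6,6'-dimethoxy-2,2'-bis[bis(3,4,5-trifluorophenyl)phosphino]-1,1'-biphenyl (7 mol%), toluene–H2O, 23 °C
Reagents that add atoms: none
Why: Hayashi–Miyaura reaction (asymmetric 1,4-addition catalysed by monovalent rhodium): the aryl–rhodium species adds to C2 of the chromone on the face left open by the (S)-biaryl diphosphine, the sense that gives (S)-3-arylcycloalkanones and here 2S in unit 2 under catalyst control, and the base-free medium protects both flavanones from retro-oxa-Michael racemisation.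

Step 10
Reactants: 21 (2S)-5,7-bis(benzyloxy)-2-[4-({(2S)-5,7-bis(benzyloxy)-2-[4-(benzyloxy)phenyl]-4-oxo-3,4-dihydro-2H-chromen-6-yl}oxy)phenyl]-2,3-dihydro-4H-chromen-4-one
Product: 22 (2S)-5,7-dihydroxy-2-[4-({(2S)-5,7-dihydroxy-2-(4-hydroxyphenyl)-4-oxo-3,4-dihydro-2H-chromen-6-yl}oxy)phenyl]-2,3-dihydro-4H-chromen-4-one
Conditions: H2 (1 atm), Pd/C, EtOAc–MeOH, 23 °C
Reagents that add atoms: none
Why: Hydrogenolysis of the five benzyl ethers over Pd/C under neutral conditions frees all phenols without touching the diaryl ether, the ketones or the two stereocentres, which are labile only to base.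

Compound list
1 | 3,5-bis(benzyloxy)phenol | Oc1cc(OCc2ccccc2)cc(OCc2ccccc2)c1 | starting material
2 | 3,5-bis(benzyloxy)phenyl N-isopropylcarbamate | CC(C)NC(=O)Oc1cc(OCc2ccccc2)cc(OCc2ccccc2)c1 | intermediate
3 | 3,5-bis(benzyloxy)phenyl N-(tert-butyldimethylsilyl)-N-isopropylcarbamate | CC(C)N(C(=O)Oc1cc(OCc2ccccc2)cc(OCc2ccccc2)c1)[Si](C)(C)C(C)(C)C | intermediate
4 | 2-lithio derivative of 3 | CC(C)N(C(=O)Oc1cc(OCc2ccccc2)cc(OCc2ccccc2)c1[Li])[Si](C)(C)C(C)(C)C | intermediate
5 | 3,5-bis(benzyloxy)-2-(trimethylsilyl)phenyl N-(tert-butyldimethylsilyl)-N-isopropylcarbamate | CC(C)N(C(=O)Oc1cc(OCc2ccccc2)cc(OCc2ccccc2)c1[Si](C)(C)C)[Si](C)(C)C(C)(C)C | intermediate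
6 | 3,5-bis(benzyloxy)-2-(trimethylsilyl)phenyl N-isopropylcarbamate | CC(C)NC(=O)Oc1cc(OCc2ccccc2)cc(OCc2ccccc2)c1[Si](C)(C)C | intermediate
7 | 3,5-bis(benzyloxy)-2-(trimethylsilyl)phenol | Oc1cc(OCc2ccccc2)cc(OCc2ccccc2)c1[Si](C)(C)C | intermediate
8 | 3,5-bis(benzyloxy)-2-(trimethylsilyl)phenyl trifluoromethanesulfonate | C[Si](C)(C)c1c(OS(=O)(=O)C(F)(F)F)cc(OCc2ccccc2)cc1OCc1ccccc1 | intermediate
9 | 1-[2,4-bis(benzyloxy)-6-hydroxyphenyl]ethan-1-one | CC(=O)c1c(O)cc(OCc2ccccc2)cc1OCc1ccccc1 | starting material
10 | potassium 3-acetyl-2,6-bis(benzyloxy)-4-hydroxyphenyl sulfate | CC(=O)c1c(O)cc(OCc2ccccc2)c(OS(=O)(=O)[O-])c1OCc1ccccc1.[K+] | intermediate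
11 | 1-[2,4-bis(benzyloxy)-3,6-dihydroxyphenyl]ethan-1-one | CC(=O)c1c(O)cc(OCc2ccccc2)c(O)c1OCc1ccccc1 | intermediate
12 | 4-fluorobenzaldehyde | O=Cc1ccc(F)cc1 | starting material
13 | 4-[3-acetyl-2,6-bis(benzyloxy)-4-hydroxyphenoxy]benzaldehyde | CC(=O)c1c(O)cc(OCc2ccccc2)c(Oc2ccc(C=O)cc2)c1OCc1ccccc1 | intermediate
14 | 4-{2,6-bis(benzyloxy)-3-[(E)-3-(dimethylamino)prop-2-enoyl]-4-hydroxyphenoxy}benzaldehyde | CN(C)/C=C/C(=O)c1c(O)cc(OCc2ccccc2)c(Oc2ccc(C=O)cc2)c1OCc1ccccc1 | intermediate
15 | 4-{[5,7-bis(benzyloxy)-4-oxo-4H-chromen-6-yl]oxy}benzaldehyde | O=Cc1ccc(Oc2c(OCc3ccccc3)cc3occc(=O)c3c2OCc2ccccc2)cc1 | intermediate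
16 | (4S)-4-(4-{[5,7-bis(benzyloxy)-4-oxo-4H-chromen-6-yl]oxy}phenyl)oxetan-2-one | O=C1C[C@@H](c2ccc(Oc3c(OCc4ccccc4)cc4occc(=O)c4c3OCc3ccccc3)cc2)O1 | intermediate
17 | 3,5-bis(benzyloxy)benzyne (1,2-didehydro-3,5-bis(benzyloxy)benzene) | C1#CC(OCc2ccccc2)=CC(OCc2ccccc2)=C1 | intermediate
18 | cesium (1S)-1-(4-{[5,7-bis(benzyloxy)-4-oxo-4H-chromen-6-yl]oxy}phenyl)-3-fluoro-3-oxopropan-1-olate | [Cs+].[O-][C@@H](CC(F)=O)c1ccc(Oc2c(OCc3ccccc3)cc3occc(=O)c3c2OCc2ccccc2)cc1 | intermediate
19 | (2S)-5,7-bis(benzyloxy)-2-(4-{[5,7-bis(benzyloxy)-4-oxo-4H-chromen-6-yl]oxy}phenyl)-2,3-dihydro-4H-chromen-4-one | O=C1C[C@@H](c2ccc(Oc3c(OCc4ccccc4)cc4occc(=O)c4c3OCc3ccccc3)cc2)Oc2cc(OCc3ccccc3)cc(OCc3ccccc3)c21 | intermediate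
20 | [4-(benzyloxy)phenyl]boronic acid | OB(O)c1ccc(OCc2ccccc2)cc1 | starting material
21 | penta-O-benzyl ether of the target, (2S) in both flavanone units | O=C1C[C@@H](c2ccc(Oc3c(OCc5ccccc5)cc4c(c3OCc5ccccc5)C(=O)C[C@@H](c3ccc(OCc5ccccc5)cc3)O4)cc2)Oc2cc(OCc3ccccc3)cc(OCc3ccccc3)c21 | intermediate
22 | (2S,2''S)-2,3,2'',3''-tetrahydrohinokiflavone, CNP0184214.1 | O=C1C[C@@H](c2ccc(Oc3c(O)cc4c(c3O)C(=O)C[C@@H](c3ccc(O)cc3)O4)cc2)Oc2cc(O)cc(O)c21 | target

Total step count: 10. Longest linear sequence: 7 (steps 4 to 10, from 9 to 22); the aryne branch (steps 1 to 3) joins at step 8.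

Steps most likely to fail

Step 8 is the least certain.
- Fluoride or the alkoxide may deprotonate C3 of the lactone and open it by E1cB elimination. The ring could then still form by carboxylate addition to the aryne, acyl shift and oxa-Michael closure, but the stereochemical information would be lost.
- The alkoxide may also start oligomerisation of the lactone or add to C2 of the chromone.
- The aryl anion may be protonated before it reaches the acyl group.

The fallback uses known chemistry and takes O1 from the phenol instead. The six-membered ring is still grown out of a four-membered lactone, but in two separate operations. It sets out from 15 and 1. The cycloaddition of step 7 run with O-trimethylsilylquinine should give the (4R)-β-lactone F1. Phenol 1 with K2CO3 in DMF should open it at the benzylic carbon by SN2 alkyl–oxygen cleavage with inversion, giving after acidification the (3S)-3-aryloxypropanoic acid F2. Trifluoroacetic anhydride in CH2Cl2 at 0 °C should then close ring C by intramolecular Friedel–Crafts acylation at either of the two equivalent ortho positions. This comes back to the route at 19.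

Step 7 may suffer from three processes:
- slow addition of the ammonium enolate to a donor-substituted aromatic aldehyde;
- competing dimerisation of ketene;
- ionisation or decarboxylation of the benzylic lactone during isolation.

The fallback separates C–C bond formation from ring closure and sets out from 15. A Mukaiyama aldol addition of 1-(tert-butylsulfanyl)-1-(trimethylsilyloxy)ethene under Ti(OiPr)4/(S)-BINOL catalysis, with desilylating work-up, should give the (3S)-β-hydroxy thioester F3. Thiophilic activation with Hg(OCOCF3)2 in MeCN should lactonise it without touching the carbinol C–O bond, so with retention. This comes back to the route at 16.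

Step 4 may stall at low conversion. It may also over-oxidise the electron-rich ring or lose a benzyl ether during the acid hydrolysis of the sulfate.

The fallback builds the oxygenation pattern before the acetyl group and sets out from 1. Teuber oxidation with (KSO3)2NO in buffered aqueous acetone should give the 2,6-bis(benzyloxy)-1,4-benzoquinone F4. Na2S2O4 should reduce it to the 2,6-bis(benzyloxy)hydroquinone F5. C-acetylation with AcOH/BF3·OEt2 (Friedel–Crafts/Fries type) can only occur ortho to the unhindered hydroxyl. This comes back to the route at 11.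

Further compounds
F1 | step 8 | (4R)-4-(4-{[5,7-bis(benzyloxy)-4-oxo-4H-chromen-6-yl]oxy}phenyl)oxetan-2-one | O=C1C[C@H](c2ccc(Oc3c(OCc4ccccc4)cc4occc(=O)c4c3OCc3ccccc3)cc2)O1
F2 | step 8 | (3S)-3-[3,5-bis(benzyloxy)phenoxy]-3-(4-{[5,7-bis(benzyloxy)-4-oxo-4H-chromen-6-yl]oxy}phenyl)propanoic acid | OC(=O)C[C@@H](c1ccc(Oc2c(OCc3ccccc3)cc3occc(=O)c3c2OCc2ccccc2)cc1)Oc1cc(OCc2ccccc2)cc(OCc2ccccc2)c1
F3 | step 7 | S-tert-butyl (3S)-3-(4-{[5,7-bis(benzyloxy)-4-oxo-4H-chromen-6-yl]oxy}phenyl)-3-hydroxypropanethioate | CC(C)(C)SC(=O)C[C@H](O)c1ccc(Oc2c(OCc3ccccc3)cc3occc(=O)c3c2OCc2ccccc2)cc1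
F4 | step 4 | 2,6-bis(benzyloxy)cyclohexa-2,5-diene-1,4-dione | O=C1C=C(OCc2ccccc2)C(=O)C(OCc2ccccc2)=C1
F5 | step 4 | 2,6-bis(benzyloxy)benzene-1,4-diol | Oc1cc(OCc2ccccc2)c(O)c(OCc2ccccc2)c1
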